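**Retrosynthetic overview**
- The pyranone ring (O1, C2, C3, C4, C4a, C8a) is cut last. C2–C3 comes from an isovanillin-derived 3-arylpropanoyl unit by Claisen acylation of a C4 methyl ketone, and O1–C8a closes by acid onto a C8a dimethyl ketal once sulfur is removed.
- The strategy rests on this feature of the carbocycle (C4a, C5, C6, C7, C8, C8a): C4 on C4a and O7 on C7 stand 1,4 across the ring, like the carbonyl carbon and ring oxygen of a 2-pyrone, and C8(Cl)–C8a(O) is a chloroketene acetal. The ring is therefore cut at C4a–C8a and C7–C8 into (S)-3-(p-tolylsulfinyl)-2-pyrone and 2-chloro-1,1-dimethoxyethene.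
- The bridged lactone is opened by MeLi while C5=C6 is still an alkene. The 5,6-diol is then delivered from the free 7-OH before sulfur is removed, so no 7-oxy-8-chloro-7,8-dihydrochromone (an arene hydrate that would aromatise) is ever formed.
- Ring order: carbocycle first (step 3), pyranone ring last (step 14).

Key step: step 3

Assumption: atom numbers are those of the target chromone throughout; hydroxy ketone 9 may sit partly as its bridged hemiketal (O7 on C4) and is written in the open form.

Step 1
Reactants: 1 3-bromo-2H-pyran-2-one; 2 (1R,2S,5R)-menthyl (S)-4-methylbenzenesulfinate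
Product: 4 (S)-3-(p-tolylsulfinyl)-2H-pyran-2-one, via lithium methyl(pyron-3-yl)cuprate 3 (not isolated)
Conditions: Me2CuLi (from CuI and MeLi), THF–Et2O, −78 °C; then 2, −78 → 0 °C
Reagents that add atoms: none
Why: Bromine–copper exchange gives the 3-cuprio-2-pyrone, which attacks sulfur of the sulfinate ester with inversion (Andersen sulfoxide synthesis), so the (S)-sulfinate should give the (S)-sulfoxide as one enantiomer; the sulfur stereocentre is bought in because enantioselective oxidation of a sulfide flanked by two sp2 carbons is unreliable.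

Step 2
Reactants: 5 2-chloro-1,1,1-trimethoxyethane
Product: 6 2-chloro-1,1-dimethoxyethene
Conditions: Me3SiOTf, iPr2NEt, CH2Cl2, −20 → 23 °C; distil
Reagents that add atoms: none
Why: The silyl triflate removes one methoxide to give the dimethoxycarbenium ion and the hindered amine takes the acidified CHCl proton (1,2-elimination of methanol from an ortho ester to a ketene acetal).

Step 3
Reactants: 4 (S)-3-(p-tolylsulfinyl)-2H-pyran-2-one; 6 2-chloro-1,1-dimethoxyethene
Product: 7 bridged sulfinyl lactone (7-chloro-8,8-dimethoxy-4-[(S)-p-tolylsulfinyl]-2-oxabicyclo[2.2.2]oct-5-en-3-one; in target numbering C4 lactone carbonyl, O7 ring oxygen, sulfur on C4a, C8a dimethyl ketal, C8–Cl on the side of the C5=C6 bridge)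
Conditions: 6 (3 equiv), CH2Cl2, 23 °C, dark; 10 kbar if slow
Reagents that add atoms: none
Why: Inverse-electron-demand Diels–Alder reaction in which the sulfinyl group lowers the LUMO of the pyrone diene, the nucleophilic CHCl carbon of 6 bonds to the pyrone carbon next to the ring oxygen (C7–C8) and the acetal carbon to the sulfinyl-bearing carbon (C4a–C8a) in a concerted, asynchronous, suprafacial [4+2]; the closest known reactions are the cycloadditions of 3-sulfinyl-, 3-sulfonyl- and 3-bromo-2-pyrones with vinyl ethers and 1,1-dimethoxyethene, which stop at the bridged lactone when kept near room temperature. The carbocycle is closed by this intermolecular [4+2] annulation as a 2-oxabicyclo[2.2.2]oct-5-ene whose lactone bridge already holds C4 and O7. C4a and C7 are the bridgeheads, so C4 and O7 are cis by construction, and their absolute sense follows from the diene face attacked, which the (S)-sulfur chooses: with S–O turned away from the lactone C=O, p-tolyl covers one face and 6 should add to the lone-pair face. C8 is set by endo placement of chlorine under the diene, away from the ring-oxygen lone pairs, which puts Cl on the side of the new C5=C6 bridge, trans to O7. Regioselectivity comes from the polarity match, endo selectivity from the usual preference of heteroatom substituents in such cycloadditions, and facial selectivity from sulfur.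

Step 4
Reactants: 7 bridged sulfinyl lactone
Product: 8 bridged sulfonyl lactone (7-chloro-8,8-dimethoxy-4-(p-tolylsulfonyl)-2-oxabicyclo[2.2.2]oct-5-en-3-one; same configuration at carbon)
Conditions: mCPBA, NaHCO3, CH2Cl2, 0 → 23 °C
Reagents that add atoms: mCPBA, OOC(=O)c1cccc(Cl)c1
Why: Peracid oxidation of sulfoxide to sulfone should be faster than epoxidation of the deactivated bridged alkene, and the sulfone removes the allyl sulfoxide [2,3]-shift (Mislow–Evans), sulfoxide syn-elimination and sulfoxide–lithium exchange that would threaten the following steps; carbon stereocentres are untouched.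

Step 5
Reactants: 8 bridged sulfonyl lactone
Product: 9 hydroxy methyl ketone (cyclohex-2-ene with acetyl (C4) and p-tolylsulfonyl on C4a, C5=C6, 7-OH cis to acetyl, 8-Cl trans to 7-OH, C8a dimethyl ketal)
Conditions: MeLi (1.1 equiv), THF, −78 °C; AcOH, −78 °C
Reagents that add atoms: methyllithium, [Li]C
Why: Acyl substitution of the strained lactone by the small organolithium, which can reach the carbonyl from the C5=C6 side (the other side is covered by a ketal methoxy group, and an oxygen on C5 would close this side too, hence opening before dihydroxylation); the quench at −78 °C keeps the C7 alkoxide from displacing the trans chloride, from a second addition and from retro-Claisen acetyl transfer, and no stereocentre changes.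

Step 6
Reactants: 9 hydroxy methyl ketone
Product: 10 chelated osmate ester of the 5,6-diol (dioxo-osmium glycolate on O5 and O6 with TMEDA bound to osmium, 7-OH free, O5, O6 and O7 all cis)
Conditions: OsO4 (1.05 equiv), TMEDA (1.1 equiv), CH2Cl2, −78 °C
Reagents that add atoms: osmium tetroxide, O=[Os](=O)(=O)=O; TMEDA, CN(C)CCN(C)C
Why: Hydroxyl-directed dihydroxylation in which the OsO4·TMEDA complex is hydrogen-bonded by the allylic 7-OH and adds to C5=C6 from the O7 face, setting C5 and C6 cis to O7; the chelated ester of hexavalent osmium is stable to chromatography and is kept as the diol protecting group.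

Step 7
Reactants: 10 chelated osmate ester
Product: 11 7-O-TBS osmate ester
Conditions: tBuMe2SiCl, imidazole, DMAP (cat.), DMF, 23 °C
Reagents that add atoms: tert-butyldimethylsilyl chloride, CC(C)(C)[Si](C)(C)Cl
Why: Silylation of the only free hydroxyl while O5 and O6 are held on osmium gives full regiocontrol and keeps O5, which is β to the sulfonyl ketone, away from base (no retro-aldol ring opening).

Step 8
Reactants: 11 7-O-TBS osmate ester
Product: 13 acetonide methyl ketone (5,6-O-isopropylidene, 7-OTBS, 8-Cl, C8a dimethyl ketal, acetyl and sulfonyl on C4a), via 5,6-diol 12 (not isolated)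
Conditions: HCl in MeOH, 0 °C; then 2,2-dimethoxypropane, 0 → 23 °C
Reagents that add atoms: 2,2-dimethoxypropane, COC(C)(C)OC
Why: Acid takes TMEDA off osmium and methanolysis frees the cis-5,6-diol, which is caught at once as the acetonide (ketalisation) because O7 is blocked; acid is used instead of amine or sulfite cleavage so that 5-OH never meets base.

Step 9
Reactants: 14 isovanillin
Product: 15 4-methoxy-3-(methoxymethoxy)benzaldehyde
Conditions: MOMCl, iPr2NEt, CH2Cl2, 0 → 23 °C
Reagents that add atoms: chloromethyl methyl ether, COCCl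
Why: O-Alkylation of the phenol to its MOM ether, which is acid-labile like the other protecting groups.

Step 10
Reactants: 15 4-methoxy-3-(methoxymethoxy)benzaldehyde
Product: 16 (E)-3-[4-methoxy-3-(methoxymethoxy)phenyl]prop-2-enoic acid
Conditions: malonic acid, pyridine, piperidine (cat.), 90 °C
Reagents that add atoms: malonic acid, OC(=O)CC(=O)O
Why: Knoevenagel condensation with decarboxylation (Doebner modification) gives the (E)-cinnamic acid.

Step 11
Reactants: 16 (E)-3-[4-methoxy-3-(methoxymethoxy)phenyl]prop-2-enoic acid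
Product: 17 3-[4-methoxy-3-(methoxymethoxy)phenyl]propanoic acid
Conditions: H2 (1 atm), Pd/C, EtOAc, 23 °C
Reagents that add atoms: none
Why: Catalytic hydrogenation of the conjugated alkene; the aryl ethers are not touched.

Step 12
Reactants: 17 3-[4-methoxy-3-(methoxymethoxy)phenyl]propanoic acid
Product: 18 1-{3-[4-methoxy-3-(methoxymethoxy)phenyl]propanoyl}-1H-benzotriazole
Conditions: 1H-benzotriazole, DCC, CH2Cl2, 0 → 23 °C
Reagents that add atoms: 1H-benzotriazole, c1ccc2[nH]nnc2c1
Why: Carbodiimide coupling gives the N-acylbenzotriazole, a neutral C-acylating agent for ketone enolates.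

Step 13
Reactants: 13 acetonide methyl ketone; 18 N-acylbenzotriazole
Product: 20 β-diketone sulfone (C4a–C(=O)–CH2–C(=O)–CH2CH2Ar; ring as in 13), via lithium enolate 19 (not isolated)
Conditions: LiN(SiMe3)2 (2.2 equiv), THF, −78 °C; then 18, −78 → −30 °C; AcOH
Reagents that add atoms: none
Why: Crossed Claisen acylation in which the ketone can enolise only toward its methyl group (C4a is quaternary) and the lithium enolate is C-acylated by 18; the second equivalent of base holds the product as its diketonate, which shields C4 from retro-Claisen loss of the sulfonyl carbanion.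

Step 14
Reactants: 20 β-diketone sulfone
Product: 22 protected chromone (5,6-O-isopropylidene, 7-OTBS, 8-Cl, aryl OMOM), via desulfonylated diketone 21 (not isolated)
Conditions: SmI2 (2.5 equiv), THF–MeOH, −78 °C; then CSA (0.3 equiv), CH2Cl2, 23 °C
Reagents that add atoms: none
Why: Reductive desulfonylation of the β-keto sulfone by SmI2 with protonation of the samarium enolate by methanol at −78 °C, then acid-catalysed loss of methanol from the β-keto ketal (the second methoxy assists, so the ketal oxygen should leave in preference to the dioxolane oxygen on C5) and attack of the diketone enol oxygen on C8a with loss of the second methanol (cyclodehydration to the 4-pyranone), which removes the C4a stereocentre.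

Step 15
Reactants: 22 protected chromone
Product: 23 (5S,6S,7S,8R)-8-chloro-5,6,7-trihydroxy-2-[2-(3-hydroxy-4-methoxyphenyl)ethyl]-5,6,7,8-tetrahydro-4H-chromen-4-one
Conditions: TFA–H2O (9:1), 0 → 23 °C
Reagents that add atoms: none
Why: Aqueous acid hydrolysis removes acetonide, silyl ether and MOM ether in one operation; C8–Cl is not activated toward ionisation and no stereocentre is touched.

**Compound list**
1 | 3-bromo-2H-pyran-2-one | O=c1occcc1Br | starting material
2 | (1R,2S,5R)-menthyl (S)-4-methylbenzenesulfinate | C[C@@H]1CC[C@H]([C@@H](C1)O[S@](=O)c2ccc(C)cc2)C(C)C | starting material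
3 | lithium methyl(2-oxo-2H-pyran-3-yl)cuprate | [Li+].C[Cu-]c1cccoc1=O | intermediate
4 | (S)-3-(p-tolylsulfinyl)-2H-pyran-2-one | O=c1occcc1[S@@](=O)c1ccc(C)cc1 | intermediate
5 | 2-chloro-1,1,1-trimethoxyethane | COC(CCl)(OC)OC | starting material
6 | 2-chloro-1,1-dimethoxyethene | ClC=C(OC)OC | intermediate
7 | bridged sulfinyl lactone, 7-chloro-8,8-dimethoxy-4-[(S)-p-tolylsulfinyl]-2-oxabicyclo[2.2.2]oct-5-en-3-one, Cl syn to the alkene bridge | O=C1O[C@H]2C=C[C@]1([S@@](=O)c3ccc(C)cc3)C(OC)(OC)[C@@H]2Cl | intermediate
8 | bridged sulfonyl lactone, 7-chloro-8,8-dimethoxy-4-(p-tolylsulfonyl)-2-oxabicyclo[2.2.2]oct-5-en-3-one | O=C1O[C@H]2C=C[C@]1(S(=O)(=O)c3ccc(C)cc3)C(OC)(OC)[C@@H]2Cl | intermediate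
9 | hydroxy methyl ketone (C4a acetyl and sulfonyl, C5=C6, 7-OH cis to acetyl, 8-Cl trans to 7-OH, C8a dimethyl ketal) | CC(=O)[C@]1(S(=O)(=O)c2ccc(C)cc2)C=C[C@H](O)[C@@H](Cl)C1(OC)OC | intermediate
10 | chelated osmate ester of the all-cis 5,6,7-triol (osmium on O5 and O6, TMEDA on osmium, 7-OH free) | CC(=O)[C@]1(S(=O)(=O)c2ccc(C)cc2)[C@@H]3O[Os](=O)(=O)O[C@@H]3[C@H](O)[C@@H](Cl)C1(OC)OC.CN(C)CCN(C)C | intermediate
11 | 7-O-TBS osmate ester | CC(=O)[C@]1(S(=O)(=O)c2ccc(C)cc2)[C@@H]3O[Os](=O)(=O)O[C@@H]3[C@H](O[Si](C)(C)C(C)(C)C)[C@@H](Cl)C1(OC)OC.CN(C)CCN(C)C | intermediate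
12 | 7-O-TBS 5,6-diol | CC(=O)[C@]1(S(=O)(=O)c2ccc(C)cc2)[C@H](O)[C@H](O)[C@H](O[Si](C)(C)C(C)(C)C)[C@@H](Cl)C1(OC)OC | intermediate
13 | acetonide methyl ketone (5,6-O-isopropylidene, 7-OTBS) | CC(=O)[C@]1(S(=O)(=O)c2ccc(C)cc2)[C@@H]3OC(C)(C)O[C@@H]3[C@H](O[Si](C)(C)C(C)(C)C)[C@@H](Cl)C1(OC)OC | intermediate
14 | isovanillin | COc1ccc(C=O)cc1O | starting material
15 | 4-methoxy-3-(methoxymethoxy)benzaldehyde | COCOc1cc(C=O)ccc1OC | intermediate
16 | (E)-3-[4-methoxy-3-(methoxymethoxy)phenyl]prop-2-enoic acid | COCOc1cc(/C=C/C(=O)O)ccc1OC | intermediate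
17 | 3-[4-methoxy-3-(methoxymethoxy)phenyl]propanoic acid | COCOc1cc(CCC(=O)O)ccc1OC | intermediate
18 | 1-{3-[4-methoxy-3-(methoxymethoxy)phenyl]propanoyl}-1H-benzotriazole | COCOc1cc(CCC(=O)n2nnc3ccccc32)ccc1OC | intermediate
19 | lithium enolate of 13 (enolised toward the methyl group) | [Li+].C=C([O-])[C@]1(S(=O)(=O)c2ccc(C)cc2)[C@@H]3OC(C)(C)O[C@@H]3[C@H](O[Si](C)(C)C(C)(C)C)[C@@H](Cl)C1(OC)OC | intermediate
20 | β-diketone sulfone | COCOc1cc(CCC(=O)CC(=O)[C@]2(S(=O)(=O)c3ccc(C)cc3)[C@@H]4OC(C)(C)O[C@@H]4[C@H](O[Si](C)(C)C(C)(C)C)[C@@H](Cl)C2(OC)OC)ccc1OC | intermediate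
21 | desulfonylated diketone ketal (C4a–H, both epimers) | COCOc1cc(CCC(=O)CC(=O)C2[C@@H]4OC(C)(C)O[C@@H]4[C@H](O[Si](C)(C)C(C)(C)C)[C@@H](Cl)C2(OC)OC)ccc1OC | intermediate
22 | protected chromone (5,6-O-isopropylidene, 7-OTBS, 8-Cl, aryl OMOM) | COCOc1cc(CCc2cc(=O)c3c(o2)[C@H](Cl)[C@@H](O[Si](C)(C)C(C)(C)C)[C@H]4OC(C)(C)O[C@@H]34)ccc1OC | intermediate
23 | (5S,6S,7S,8R)-8-chloro-5,6,7-trihydroxy-2-[2-(3-hydroxy-4-methoxyphenyl)ethyl]-5,6,7,8-tetrahydro-4H-chromen-4-one | COc1ccc(CCc2cc(=O)c3c(o2)[C@H](Cl)[C@@H](O)[C@@H](O)[C@H]3O)cc1O | target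

**Step count**
Total steps: 15. Longest linear sequence: 10 (steps 1, 3–8, 13–15, from 3-bromo-2H-pyran-2-one).

**Steps most likely to fail**

1. Step 3. The chlorine substituent makes the ketene acetal a weaker nucleophile, so the cycloaddition may be slow at the temperatures where the bridged lactone survives; CO2 loss and aromatisation then take over, or sulfur discriminates the two diene faces too weakly. Fallback, setting out from 4: oxidation with mCPBA gives 3-(p-tolylsulfonyl)-2H-pyran-2-one F1, a stronger acceptor diene of the same class. Its cycloaddition with 6 near 0 °C should give the sulfone lactone directly as the racemate, that is 8 together with the enantiomer of 8 F2. Compound 8 is then taken by preparative chromatography on a chiral stationary phase, and the route is rejoined at 8.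

2. Step 6. Hydrogen-bond delivery from 7-OH may lose to steric approach from the other face, because the acetyl group on C4a is expected to sit pseudo-axial on the O7 face; the diol would then form trans to O7. Fallback, setting out from 8: the MeLi adduct is trapped at −78 °C with Et3SiOTf before the bridge opens, as the bridged triethylsilyl methyl ketal F3. In this rigid bicycle the alkene face under the C8a–C8 bridge is blocked by chlorine and a methoxy group, so OsO4 (cat.) with N-methylmorpholine N-oxide (Upjohn dihydroxylation) should give the bridged diol F4 on the O-bridge side by steric control alone. 2,2-Dimethoxypropane with PPTS gives the bridged acetonide F5, where only O5 and O6 are free to react. HF·pyridine in THF releases the 7-hydroxy acetonide ketone F6 without a basic alkoxide, and tBuMe2SiOTf with 2,6-lutidine gives 13, where the route is rejoined.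

3. Step 14. Electron transfer may be slow or unselective in the presence of the enolised, acidic 1,3-diketone, and the C4a enol(ate) may expel the acetonide oxygen on C5 in competition with methanol from C8a. Fallback, setting out from 13: SmI2 in THF–MeOH reduces the simple β-keto sulfone 13 to the desulfonylated methyl ketone F7 (C4a–H, both epimers). CSA eliminates methanol to the β-methoxy enone F8 (C4a=C8a–OMe). Its methyl ketone is acylated (LiN(SiMe3)2 at −78 °C, then 18) to the diketone F9, and CSA closes the pyranone to 22, where the route is rejoined. The reduction then runs on a substrate without the diketone, and the pyranone is made by acylation and cyclodehydration of a β-alkoxy enone.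

**Further compounds**
F1 | step 3 | 3-(p-tolylsulfonyl)-2H-pyran-2-one | O=c1occcc1S(=O)(=O)c1ccc(C)cc1
F2 | step 3 | enantiomer of 8 | O=C1O[C@@H]2C=C[C@@]1(S(=O)(=O)c3ccc(C)cc3)C(OC)(OC)[C@H]2Cl
F3 | step 6 | bridged triethylsilyl methyl ketal (7-chloro-8,8-dimethoxy-3-methyl-4-(p-tolylsulfonyl)-3-(triethylsilyloxy)-2-oxabicyclo[2.2.2]oct-5-ene, methyl syn to the alkene) | C[C@@]1(O[Si](CC)(CC)CC)O[C@H]2C=C[C@]1(S(=O)(=O)c3ccc(C)cc3)C(OC)(OC)[C@@H]2Cl
F4 | step 6 | bridged diol (5,6-diol on the side of the oxygen bridge) | C[C@@]1(O[Si](CC)(CC)CC)O[C@H]2[C@@H](O)[C@@H](O)[C@]1(S(=O)(=O)c3ccc(C)cc3)C(OC)(OC)[C@@H]2Cl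
F5 | step 6 | bridged acetonide | C[C@@]1(O[Si](CC)(CC)CC)O[C@H]2[C@H]4OC(C)(C)O[C@H]4[C@]1(S(=O)(=O)c3ccc(C)cc3)C(OC)(OC)[C@@H]2Cl
F6 | step 6 | 7-hydroxy acetonide methyl ketone (13 without the silyl group) | CC(=O)[C@]1(S(=O)(=O)c2ccc(C)cc2)[C@@H]3OC(C)(C)O[C@@H]3[C@H](O)[C@@H](Cl)C1(OC)OC
F7 | step 14 | desulfonylated methyl ketone (C4a–H, both epimers) | CC(=O)C1[C@@H]3OC(C)(C)O[C@@H]3[C@H](O[Si](C)(C)C(C)(C)C)[C@@H](Cl)C1(OC)OC
F8 | step 14 | β-methoxy enone (C4a=C8a–OMe, acetyl on C4a) | CC(=O)C1=C(OC)[C@H](Cl)[C@@H](O[Si](C)(C)C(C)(C)C)[C@H]3OC(C)(C)O[C@@H]13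
F9 | step 14 | diketone of the β-methoxy enone | COCOc1cc(CCC(=O)CC(=O)C2=C(OC)[C@H](Cl)[C@@H](O[Si](C)(C)C(C)(C)C)[C@H]3OC(C)(C)O[C@@H]23)ccc1OC
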